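**Assumption:** the SMILES is read as (2S,3R)-3-[(1E)-3-oxononadec-1-en-1-yl]oxirane-2-carboxylic acid, a trans-epoxide. Chain numbering used below: C1 = carboxyl, C2/C3 = oxirane carbons, C4=C5 = alkene, C6 = ketone, C7–C22 = hexadecyl. Cyclopentadienyl rings are drawn as σ-bonded rings in the SMILES of zirconium compounds.

## Retrosynthetic overview

1. Target acid ⇐ its ethyl ester (hydrolysis last).
2. C5–C6 bond ⇐ heptadecanoyl anion donor (acylzirconocene from hexadec-1-ene, (C5H5)2Zr(H)Cl and CO) + (E)-alkenyl iodide. The acyl carbon, normally an electrophile, is the nucleophile toward the electrophilic alkenyl halide carbon.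
3. (E)-Alkenyl iodide ⇐ trans-epoxy aldehyde by iodo-olefination (CHI3 supplies C5).
4. Epoxy aldehyde ⇐ ethyl (2E)-4-oxobut-2-enoate by organocatalytic asymmetric epoxidation, which sets both stereocentres.
5. Ring order: the oxirane is the only ring; it is formed first and carried through intact.

## Route

**Step 1**
Reactants: 1 ethyl (2E)-4-oxobut-2-enoate
Product: 2 ethyl (2S,3S)-3-formyloxirane-2-carboxylate
Conditions: (S)-2-{bis[3,5-bis(trifluoromethyl)phenyl](trimethylsilyloxy)methyl}pyrrolidine (10 mol %), 35% aq H2O2 (1.3 equiv), CH2Cl2, rt, 4 h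
Reagents that add atoms: hydrogen peroxide, OO
Why: Jørgensen iminium–enamine epoxidation, in which H2O2 adds to the β-carbon of the E-iminium on the face anti to the diaryl(silyloxy)methyl group and the enamine then closes onto the O–O bond to give the trans-epoxide, which by the standard shielding model for the (S)-catalyst is the (2S,3S) isomer (the facial sense is derived from that model, not recalled from a reported assignment for this substrate).

**Step 2**
Reactants: 2 ethyl (2S,3S)-3-formyloxirane-2-carboxylate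
Product: 3 ethyl (2S,3R)-3-[(E)-2-iodoethenyl]oxirane-2-carboxylate
Conditions: CrCl2 (6 equiv), CHI3 (2 equiv), THF, 0 °C, dark, 3 h
Reagents that add atoms: iodoform, IC(I)I
Why: Takai iodo-olefination, in which the geminal dichromium carbenoid from CHI3 adds to the aldehyde and eliminates to the E-alkenyl iodide (typically ≥10:1 E:Z), leaving the epoxide stereocentres untouched (the descriptor at C3 changes only by CIP re-ranking).

**Step 3**
Reactants: 4 hexadec-1-ene; 3 ethyl (2S,3R)-3-[(E)-2-iodoethenyl]oxirane-2-carboxylate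
Product: 7 ethyl (2S,3R)-3-[(1E)-3-oxononadec-1-en-1-yl]oxirane-2-carboxylate, via hexadecylzirconocene chloride 5 (not isolated), via heptadecanoylzirconocene chloride 6 (not isolated)
Conditions: 4 (1.6 equiv), (C5H5)2Zr(H)Cl (1.5 equiv), CH2Cl2, rt, 30 min; CO (1 atm), rt, 2 h; Ar purge, evaporate, THF; then 3 (1.0 equiv), PdCl2(PPh3)2 (5 mol %), CuI (10 mol %), 0 °C to rt
Reagents that add atoms: carbon monoxide, [C-]#[O+]
Why: Proposed new method: hydrozirconation of 4 and CO insertion give acylzirconocene 6, an unmasked heptadecanoyl anion donor, whose acyl group should pass through an acylcopper species to the alkenylpalladium iodide formed by oxidative addition of 3, and reductive elimination then forms the C5–C6 bond with retention of the E geometry and without touching the epoxide; the closest known reaction type is the palladium- or copper-catalysed cross-coupling of acylzirconocene chlorides with allylic and benzylic halides and with hypervalent iodonium salts.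

**Step 4**
Reactants: 7 ethyl (2S,3R)-3-[(1E)-3-oxononadec-1-en-1-yl]oxirane-2-carboxylate
Product: 9 (2S,3R)-3-[(1E)-3-oxononadec-1-en-1-yl]oxirane-2-carboxylic acid, via lithium carboxylate 8 (not isolated)
Conditions: LiOH·H2O (1.1 equiv), THF/H2O (3:1), 0 °C, 1 h; then cold 1 M aq KHSO4 to pH 3, EtOAc
Reagents that add atoms: lithium hydroxide, [Li+].[OH-]
Why: Saponification (BAc2) of the inductively activated glycidic ester is fast at 0 °C with about one equivalent of hydroxide, and cold mild acidification frees the acid without opening the trans-epoxide or adding to the enone; no stereocentre is involved.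

## Compound list

1 | ethyl (2E)-4-oxobut-2-enoate | CCOC(=O)/C=C/C=O | starting material
2 | ethyl (2S,3S)-3-formyloxirane-2-carboxylate | O=C[C@H]1O[C@@H]1C(=O)OCC | intermediate
3 | ethyl (2S,3R)-3-[(E)-2-iodoethenyl]oxirane-2-carboxylate | I/C=C/[C@H]1O[C@@H]1C(=O)OCC | intermediate
4 | hexadec-1-ene | CCCCCCCCCCCCCCC=C | starting material
5 | chlorobis(cyclopentadienyl)(hexadecyl)zirconium (hexadecylzirconocene chloride) | CCCCCCCCCCCCCCCC[Zr](Cl)(C1C=CC=C1)C1C=CC=C1 | intermediate
6 | chlorobis(cyclopentadienyl)(heptadecanoyl)zirconium (heptadecanoylzirconocene chloride) | CCCCCCCCCCCCCCCCC(=O)[Zr](Cl)(C1C=CC=C1)C1C=CC=C1 | intermediate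
7 | ethyl (2S,3R)-3-[(1E)-3-oxononadec-1-en-1-yl]oxirane-2-carboxylate | CCCCCCCCCCCCCCCCC(=O)/C=C/[C@H]1O[C@@H]1C(=O)OCC | intermediate
8 | lithium (2S,3R)-3-[(1E)-3-oxononadec-1-en-1-yl]oxirane-2-carboxylate | [Li+].CCCCCCCCCCCCCCCCC(=O)/C=C/[C@H]1O[C@@H]1C([O-])=O | intermediate
9 | (2S,3R)-3-[(1E)-3-oxononadec-1-en-1-yl]oxirane-2-carboxylic acid | CCCCCCCCCCCCCCCCC(=O)/C=C/[C@H]1O[C@@H]1C(=O)O | target

## Step count

Total step count: 4.
Longest linear sequence: 4 steps (1 → 2 → 3 → 7 → 9). The acyl donor 6 is generated from 4 in the flask of step 3.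

## Steps most likely to fail, with fallbacks

**Step 3 (key coupling).** Transfer of the acyl group from zirconium to a neutral alkenylpalladium iodide is not established. Zerovalent palladium may ionise the vinyl epoxide in 3 or 7, and excess 6 could add to the enone of 7. The fallback sets out from 3 and returns at 7, keeping the acyl-anion logic but with a masked donor. Lithium ethoxyacetylide (ethoxyethyne, n-BuLi, THF, −78 °C) is alkylated with 1-iodopentadecane (DMPU, −78 °C to rt) to give 1-ethoxyheptadec-1-yne F1. Palladium-catalysed syn-hydrostannation (Bu3SnH, Pd(PPh3)4 2 mol %, THF, 0 °C) puts tin on the oxygen-bearing carbon and gives (E)-tributyl(1-ethoxyheptadec-1-en-1-yl)stannane F2. Stille coupling of F2 with 3 (Pd2(dba)3, AsPh3, CuI, DMF, rt) gives ethyl (2S,3R)-3-[(1E,3Z)-3-ethoxynonadeca-1,3-dien-1-yl]oxirane-2-carboxylate F3. Mild hydrolysis of the enol ether (0.1 M aq oxalic acid, THF, 0 °C) releases 7.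

**Step 2 (iodo-olefination).** Trivalent chromium salts with iodide may open the epoxide to a halohydrin, the E:Z ratio may be lower than usual, and 2 is a hydrate-prone aldehyde. The fallback sets out from 2 and returns at 3 without chromium. Homologation with dimethyl (1-diazo-2-oxopropyl)phosphonate (K2CO3, EtOH, 0 °C) gives ethyl (2S,3R)-3-ethynyloxirane-2-carboxylate F4. Hydrozirconation of the terminal alkyne ((C5H5)2Zr(H)Cl 1.1 equiv, THF, rt, 15 min) and iodinolysis (I2, 0 °C) give 3, with the E geometry fixed by syn addition.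

**Step 4 (final hydrolysis).** Hydroxide may deprotonate the γ-position of the epoxy enone (epoxide-to-ketone isomerisation) or add to the enone, and the glycidic acid is sensitive to acid. The fallback sets out from 3 and returns at 9, moving the hydrolysis to a stage with no enone. Compound 3 is saponified (LiOH, THF/H2O, 0 °C; cold KHSO4) to (2S,3R)-3-[(E)-2-iodoethenyl]oxirane-2-carboxylic acid F5. Silylation (iPr3SiCl, imidazole, CH2Cl2, 0 °C) gives tri(propan-2-yl)silyl (2S,3R)-3-[(E)-2-iodoethenyl]oxirane-2-carboxylate F6. Coupling of F6 with 6 under the step 3 conditions gives tri(propan-2-yl)silyl (2S,3R)-3-[(1E)-3-oxononadec-1-en-1-yl]oxirane-2-carboxylate F7. The silyl ester is cleaved without base (HF·pyridine, THF, 0 °C) to give 9.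

## Further compounds

F1 | step 3 | 1-ethoxyheptadec-1-yne | CCOC#CCCCCCCCCCCCCCCC
F2 | step 3 | (E)-tributyl(1-ethoxyheptadec-1-en-1-yl)stannane | CCCCCCCCCCCCCCC/C=C(\OCC)[Sn](CCCC)(CCCC)CCCC
F3 | step 3 | ethyl (2S,3R)-3-[(1E,3Z)-3-ethoxynonadeca-1,3-dien-1-yl]oxirane-2-carboxylate | CCCCCCCCCCCCCCC/C=C(\OCC)/C=C/[C@H]1O[C@@H]1C(=O)OCC
F4 | step 2 | ethyl (2S,3R)-3-ethynyloxirane-2-carboxylate | C#C[C@H]1O[C@@H]1C(=O)OCC
F5 | step 4 | (2S,3R)-3-[(E)-2-iodoethenyl]oxirane-2-carboxylic acid | I/C=C/[C@H]1O[C@@H]1C(=O)O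
F6 | step 4 | tri(propan-2-yl)silyl (2S,3R)-3-[(E)-2-iodoethenyl]oxirane-2-carboxylate | I/C=C/[C@H]1O[C@@H]1C(=O)O[Si](C(C)C)(C(C)C)C(C)C
F7 | step 4 | tri(propan-2-yl)silyl (2S,3R)-3-[(1E)-3-oxononadec-1-en-1-yl]oxirane-2-carboxylate | CCCCCCCCCCCCCCCCC(=O)/C=C/[C@H]1O[C@@H]1C(=O)O[Si](C(C)C)(C(C)C)C(C)C
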